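**Assumption:** the target structure assigns no configuration to the C8–C8' biaryl axis. The axis is therefore left uncontrolled, and the route would give the racemate if rotation about it proves slow.

## Analysis of the target

Triumbelletin (16) is made of three umbelliferone (7-hydroxy-2H-chromen-2-one) units and has six rings, all benzene or pyranone, with no sp3 carbon. Unit B is the hub. Its C8 is bonded to C8 of unit C, its C3 carries the ether oxygen that is the C7 oxygen of unit A, and its own C7 hydroxyl is free, as is that of unit C. There is no stereocentre. The only possible stereogenic element is the C8–C8' axis, which is flanked by four oxygen substituents (O1 and the C7 oxygen on each side). The sensitive groups are three lactones, which open with hydroxide or alkoxide and are Michael acceptors at C4, and two phenols. Two bonds make the synthesis hard. The biaryl bond is tetra-ortho-substituted. The C3–O ether joins the α-carbon of a lactone, which is nucleophilic by nature, to an unactivated aryl oxygen, so neither carbon of the ether invites substitution. The strategy rests on C3 of ring B: with an oxygen at C4, C3 lies between the lactone carbonyl C2 and a ketone C4 in a chromane-2,4-dione. That is the position where a diazo group can be placed and converted into an electrophilic carbenoid, which takes the O–H bond of umbelliferone. The C4 oxygen is removed afterwards.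

## Retrosynthetic reasoning

**16 to 15.** The last cut is at the two O–CH3 bonds. The C7 phenols of units B and C must be masked from the start, because a free phenol would be a second O–H donor in the key step and a ligand for palladium in the coupling. Methyl is the one group that survives strong base at 110 °C, aqueous base with palladium, a sulfonic anhydride and a metal carbenoid. The forward step has to cleave two hindered aryl methyl ethers without harming three lactones and the diaryl ether.

**15 to 14 to 13.** C4–H of ring B is traced back to C4–OH through enol triflate 14. The C4 oxygen has no place in 16, but it is what makes C3 the central carbon of a 1,3-dicarbonyl system. It is kept until the ether is in place and then removed by sulfonylation and palladium-catalysed reduction. The price is two steps, and the gain is a C3 that can be made electrophilic.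

**13 to 12 and 1.** The C3–O bond is cut. This cut releases unit A as umbelliferone 1 itself, unprotected and unmodified. The other ether bond, O–C7 of unit A, would need an activated coumarin on one side and a 3-hydroxycoumarin on the other. In the forward sense the carbenoid from diazo compound 12 must choose the O–H bond of 1 over its arene carbons. One point needs care: 13 itself has an acidic O–H at C4, so 1 has to be kept in excess over 13 throughout.

**12 to 11.** The C=N2 bond is cut. 4-Hydroxycoumarin 11 is a cyclic 1,3-dicarbonyl compound, and diazo transfer to such compounds needs no activation. C3 is remote from the crowded axis.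

**11 to 10 and 4.** The C8–C8' bond is cut between two carbons that each sit between two oxygens. Iodide 10 and boronate 4 are each one ring, each carries its heterocycle already, and each comes from a cheap phenol by iodination at the position between the two oxygens. The forward coupling must join two doubly ortho-substituted partners, which is the hardest step before the key step.

**10 to 7 and 8.** O1–C2 and C2–C3 of ring B are cut, and the C2 carbonyl carbon comes from diethyl carbonate 8 via keto ester 9. This annulation is placed before the biaryl coupling on purpose. It needs a strong base and sets free alkoxide at 110 °C, which would open and possibly isomerise the lactone of unit C if that unit were already attached.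

**7 to 6 to 5.** The O–CH3 bond at C4 and the C3–I bond are cut, which leads to 2,4-dihydroxyacetophenone 5. C3 is activated by both hydroxyl groups. The C2 hydroxyl is tied to the acetyl group by a hydrogen bond, so only the C4 hydroxyl is methylated.

**4 to 3 to 2 to 1.** The C–B, O–CH3 and C–I bonds of the unit C half are cut in turn and lead back to 1. C8 is the most nucleophilic carbon of 1. So 1 serves twice, as the source of unit C and as the O–H donor of the key step.

## Alternatives that were turned down

**Alternative 1:** Here the carbocycle of unit C is not bought but built. Its C4a–C8a and C5–C6 bonds are cut back to the 2-aryl bis(silyloxy)diene A2 and methyl propiolate A3. In the forward key step A2 and A3 undergo a [4+2] cycloaddition, and loss of methanol and of the silyl groups aromatises the adduct to the biaryl resorcylate A1. In its favour, the crowded biaryl bond is already present in A2 as an ordinary aryl–C(sp2) bond that stems from an arylacetate. No tetra-ortho cross-coupling is needed, and on this point the alternative is stronger than the chosen route. Against it, A1 is far from 16. The ester has to be turned into the pyranone of unit C. On the 2,6-dimethoxyphenyl ring one of two equivalent methoxy groups must be singled out and a carbonyl group introduced next to it for unit B. The C3 ether is not addressed at all. A2 is a moisture-sensitive ketene acetal that itself takes several steps, and the regiochemistry of the cycloaddition has to be right. The chosen strategy accepts one hard coupling (step 7) between two halves that are already coumarins, and spends its key step on the C3–O bond, which the alternative leaves open.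

**Alternative 2:** The pyranone of ring B is cut at C3=C4 and O1–C2, which gives the coumarinyloxyacetic acid A5 and the biaryl salicylaldehyde A6. The forward key step is a Perkin condensation with a carboxylic anhydride and its sodium salt at about 170 °C. The anhydride also acylates both phenols, so the product is triumbelletin diacetate A4. In its favour, C4 arrives at the right oxidation level, the ether oxygen is set by simple alkylation of 1, and only deacetylation remains after the key step. The endgame is shorter than the chosen one, and on this point the alternative is stronger. Against it, A6 needs the same crowded biaryl coupling and in addition a formyl group next to the hindered phenol. The α-aryloxy acid A5 is a weak carbon acid, so the condensation is slow and needs the high temperature. The phenol that must lactonise is flanked by the aryl group. The chosen strategy pays two extra steps for removal of the C4 oxygen, but forms the ether at 80 °C under neutral, catalytic conditions from a 4-hydroxycoumarin that a classical annulation provides.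

**Alternative 3:** The other bond of the ether, O–C7 of unit A, is cut, which gives the 3-hydroxycoumarin A8 and coumarin-7-boronic acid A9. The forward key step is a Chan–Lam coupling with a divalent copper carboxylate, an amine base and air. Its product is triumbelletin dimethyl ether A7, which is the same compound as 15. In its favour, the step runs at room temperature, nothing has to be removed from C4, and one step leads on to 16. Here the alternative is as short as a route can be after the key step. Against it, A8 is hard to reach. 3-Hydroxycoumarins are made from a salicylaldehyde by an azlactone condensation and hydrolysis, so the biaryl salicylaldehyde is needed again. The C3 hydroxyl sits next to the lactone carbonyl, chelates copper and is a weak nucleophile. A9 is electron-poor, so its transmetalation is slow and its oxidation to 1 competes. The chosen strategy uses 1 as such and makes its other partner, 12, in one step from a 4-hydroxycoumarin.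

Key step: step 9

## Route

**Step 1**
Reactants: 1 umbelliferone
Product: 2 7-hydroxy-8-iodo-2H-chromen-2-one
Conditions: I2, KI, 20% aq NH3, 0 °C to rt; then dil. H2SO4
Reagents that add atoms: iodine, [I][I]
Why: Electrophilic aromatic iodination of the phenoxide; C8 is the most nucleophilic carbon of 7-hydroxycoumarins (ortho to the oxygen, on the bond with the higher double-bond character), and this reagent is the known way to the 8-iodide.

**Step 2**
Reactants: 2 7-hydroxy-8-iodo-2H-chromen-2-one
Product: 3 8-iodo-7-methoxy-2H-chromen-2-one
Conditions: MeI, K2CO3, acetone, reflux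
Reagents that add atoms: iodomethane, CI
Why: Williamson O-methylation of the only hydroxyl group; the lactone is stable to K2CO3 in acetone.

**Step 3**
Reactants: 3 8-iodo-7-methoxy-2H-chromen-2-one
Product: 4 7-methoxy-8-(4,4,5,5-tetramethyl-1,3,2-dioxaborolan-2-yl)-2H-chromen-2-one
Conditions: B2pin2, PdCl2(dppf) (5 mol %), KOAc, 1,4-dioxane, 90 °C
Reagents that add atoms: bis(pinacolato)diboron, CC1(C)OB(OC1(C)C)B1OC(C)(C)C(C)(C)O1
Why: Miyaura borylation of an aryl iodide; KOAc is too weak a base to open the lactone or to start a Suzuki homocoupling.

**Step 4**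
Reactants: 5 2,4-dihydroxyacetophenone
Product: 6 1-(2,4-dihydroxy-3-iodophenyl)ethan-1-one
Conditions: I2, HIO3, EtOH/H2O, 40 °C
Reagents that add atoms: iodine, [I][I]; iodic acid, O[I](=O)=O
Why: Electrophilic aromatic iodination in which HIO3 reoxidises the iodide, so that all iodine is used; C3 is ortho to both hydroxyl groups, and this reagent pair is known to iodinate resacetophenone there.

**Step 5**
Reactants: 6 1-(2,4-dihydroxy-3-iodophenyl)ethan-1-one
Product: 7 1-(2-hydroxy-3-iodo-4-methoxyphenyl)ethan-1-one
Conditions: MeI (1.1 equiv), K2CO3, acetone, rt to 50 °C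
Reagents that add atoms: iodomethane, CI
Why: Selective Williamson methylation; the C2 hydroxyl is held in a hydrogen bond to the acetyl carbonyl and is flanked by iodine and acetyl, so the C4 hydroxyl reacts.

**Step 6**
Reactants: 7 1-(2-hydroxy-3-iodo-4-methoxyphenyl)ethan-1-one, 8 diethyl carbonate
Product: 10 4-hydroxy-8-iodo-7-methoxy-2H-chromen-2-one, via ethyl aroylacetate 9 (not isolated)
Conditions: NaH, toluene, 110 °C; then aq HCl
Reagents that add atoms: none
Why: Claisen-type C-ethoxycarbonylation of the ketone enolate gives 9, whose phenoxide closes onto the ester (the classical 4-hydroxycoumarin synthesis from 2-hydroxyacetophenones); the step is run while no other lactone is in the molecule, and the aryl iodide is inert to NaH.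

**Step 7**
Reactants: 10 4-hydroxy-8-iodo-7-methoxy-2H-chromen-2-one, 4 7-methoxy-8-(4,4,5,5-tetramethyl-1,3,2-dioxaborolan-2-yl)-2H-chromen-2-one
Product: 11 4-hydroxy-7-methoxy-8-(7-methoxy-2-oxo-2H-chromen-8-yl)-2H-chromen-2-one
Conditions: Pd(OAc)2 (5 mol %), SPhos (10 mol %), K3PO4, 1,4-dioxane/H2O, 90 °C; then aq HCl
Reagents that add atoms: none
Why: Suzuki–Miyaura coupling with a bulky, electron-rich dialkylbiarylphosphine, the ligand class that makes tetra-ortho-substituted biaryls accessible. Iodide 10 reacts as its potassium enolate, whose charge is remote from C8, and any lactone of unit C that the base opens to the cis-coumarinate recloses on acidification.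

**Step 8**
Reactants: 11 4-hydroxy-7-methoxy-8-(7-methoxy-2-oxo-2H-chromen-8-yl)-2H-chromen-2-one
Product: 12 3-diazo-7-methoxy-8-(7-methoxy-2-oxo-2H-chromen-8-yl)chromane-2,4-dione
Conditions: 4-acetamidobenzenesulfonyl azide, Et3N, MeCN, 0 °C to rt
Reagents that add atoms: 4-acetamidobenzenesulfonyl azide, CC(=O)Nc1ccc(cc1)S(=O)(=O)N=[N+]=[N-]
Why: Regitz diazo transfer to a cyclic 1,3-dicarbonyl compound, which is acidic enough for Et3N; C3 lies far from the crowded axis.

**Step 9**
Reactants: 12 3-diazo-7-methoxy-8-(7-methoxy-2-oxo-2H-chromen-8-yl)chromane-2,4-dione, 1 umbelliferone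
Product: 13 4-hydroxy-7-methoxy-8-(7-methoxy-2-oxo-2H-chromen-8-yl)-3-[(2-oxo-2H-chromen-7-yl)oxy]-2H-chromen-2-one
Conditions: Rh2(OAc)4 (2 mol %), 1 (3 equiv), 4 Å MS, ClCH2CH2Cl, 80 °C, slow addition of 12
Reagents that add atoms: none
Why: Rh2(OAc)4 adds to the diazo carbon of 12 and dinitrogen leaves, which gives a carbenoid bound to divalent rhodium at C3; it is flanked by the lactone carbonyl C2 and the ketone C4 and is therefore strongly electrophilic. The phenol oxygen of 1 adds to this carbon to give an oxonium ylide, and a proton shift followed by enolisation of the chromane-2,4-dione should deliver the 3-aryloxy-4-hydroxycoumarin 13. The closest known reaction type is the O–H insertion of cyclic 2-diazo-1,3-dicarbonyl compounds into phenols under dirhodium tetracarboxylate catalysis. No ring is closed and no stereocentre is formed. The step needs chemoselectivity for O–H over the aromatic C–H bonds at C6 and C8 of 1 and over Wolff ring contraction; the acceptor–acceptor carbenoid is captured by an oxygen lone pair faster than it attacks an arene, and the catalyst keeps the carbene on the metal. The two phenols of the biaryl half are methyl ethers and cannot donate, but the C4 enol O–H of 13 can, so 1 is used in threefold excess and 12 is added slowly to keep the ratio of donor to product high. That enol is also the weaker nucleophile, being a vinylogous carboxylic acid wedged between the new aryloxy group and the peri C5–H. C3 lies on the far side of ring B from the biaryl axis, so the crowding at C8 does not reach the reacting carbon.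

**Step 10**
Reactants: 13 4-hydroxy-7-methoxy-8-(7-methoxy-2-oxo-2H-chromen-8-yl)-3-[(2-oxo-2H-chromen-7-yl)oxy]-2H-chromen-2-one
Product: 14 7-methoxy-8-(7-methoxy-2-oxo-2H-chromen-8-yl)-2-oxo-3-[(2-oxo-2H-chromen-7-yl)oxy]-2H-chromen-4-yl trifluoromethanesulfonate
Conditions: Tf2O, Et3N, CH2Cl2, −78 to 0 °C
Reagents that add atoms: trifluoromethanesulfonic anhydride, O=S(=O)(OS(=O)(=O)C(F)(F)F)C(F)(F)F
Why: O-Sulfonylation of the vinylogous acid, the standard way from 4-hydroxycoumarins to 4-coumarinyl triflates; the C4 hydroxyl is the only O–H in 13.

**Step 11**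
Reactants: 14 7-methoxy-8-(7-methoxy-2-oxo-2H-chromen-8-yl)-2-oxo-3-[(2-oxo-2H-chromen-7-yl)oxy]-2H-chromen-4-yl trifluoromethanesulfonate
Product: 15 7-methoxy-8-(7-methoxy-2-oxo-2H-chromen-8-yl)-3-[(2-oxo-2H-chromen-7-yl)oxy]-2H-chromen-2-one
Conditions: Pd(OAc)2 (5 mol %), PPh3 (10 mol %), HCO2H, Et3N, DMF, 60 °C
Reagents that add atoms: none
Why: Palladium-catalysed formate reduction of an enol triflate: zerovalent palladium inserts into the C4–O bond, formate exchanges for triflate and loses CO2 to give the palladium hydride, and reductive elimination forms C4–H. The lactones, the diaryl ether and the methyl ethers are inert to these conditions.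

**Step 12**
Reactants: 15 7-methoxy-8-(7-methoxy-2-oxo-2H-chromen-8-yl)-3-[(2-oxo-2H-chromen-7-yl)oxy]-2H-chromen-2-one
Product: 16 triumbelletin, 7-hydroxy-8-(7-hydroxy-2-oxo-2H-chromen-8-yl)-3-[(2-oxo-2H-chromen-7-yl)oxy]-2H-chromen-2-one
Conditions: BBr3 (8 equiv), CH2Cl2, −78 °C to rt; then H2O
Reagents that add atoms: none
Why: Lewis-acid cleavage of aryl methyl ethers, routine for methoxycoumarins; bromide attacks only the methyl carbons, the diaryl ether has no sp3 carbon to attack, and the excess allows for boron bound to the three lactone carbonyls, which is released on aqueous work-up.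

## Compound list

1 | umbelliferone (7-hydroxy-2H-chromen-2-one) | O=c1ccc2ccc(O)cc2o1 | starting material
2 | 7-hydroxy-8-iodo-2H-chromen-2-one | O=c1ccc2ccc(O)c(I)c2o1 | intermediate
3 | 8-iodo-7-methoxy-2H-chromen-2-one | COc1ccc2ccc(=O)oc2c1I | intermediate
4 | 7-methoxy-8-(4,4,5,5-tetramethyl-1,3,2-dioxaborolan-2-yl)-2H-chromen-2-one | COc1ccc2ccc(=O)oc2c1B1OC(C)(C)C(C)(C)O1 | intermediate
5 | 2,4-dihydroxyacetophenone | CC(=O)c1ccc(O)cc1O | starting material
6 | 1-(2,4-dihydroxy-3-iodophenyl)ethan-1-one | CC(=O)c1ccc(O)c(I)c1O | intermediate
7 | 1-(2-hydroxy-3-iodo-4-methoxyphenyl)ethan-1-one | CC(=O)c1ccc(OC)c(I)c1O | intermediate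
8 | diethyl carbonate | CCOC(=O)OCC | starting material
9 | ethyl 3-(2-hydroxy-3-iodo-4-methoxyphenyl)-3-oxopropanoate | CCOC(=O)CC(=O)c1ccc(OC)c(I)c1O | intermediate
10 | 4-hydroxy-8-iodo-7-methoxy-2H-chromen-2-one | COc1ccc2c(O)cc(=O)oc2c1I | intermediate
11 | 4-hydroxy-7-methoxy-8-(7-methoxy-2-oxo-2H-chromen-8-yl)-2H-chromen-2-one | COc1ccc2c(O)cc(=O)oc2c1-c1c(OC)ccc2ccc(=O)oc12 | intermediate
12 | 3-diazo-7-methoxy-8-(7-methoxy-2-oxo-2H-chromen-8-yl)chromane-2,4-dione | [N-]=[N+]=C1C(=O)Oc2c(C1=O)ccc(OC)c2-c1c(OC)ccc2ccc(=O)oc12 | intermediate
13 | 4-hydroxy-7-methoxy-8-(7-methoxy-2-oxo-2H-chromen-8-yl)-3-[(2-oxo-2H-chromen-7-yl)oxy]-2H-chromen-2-one | O=c1ccc2ccc(Oc3c(O)c4ccc(OC)c(-c5c(OC)ccc6ccc(=O)oc56)c4oc3=O)cc2o1 | intermediate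
14 | 7-methoxy-8-(7-methoxy-2-oxo-2H-chromen-8-yl)-2-oxo-3-[(2-oxo-2H-chromen-7-yl)oxy]-2H-chromen-4-yl trifluoromethanesulfonate | O=c1ccc2ccc(Oc3c(OS(=O)(=O)C(F)(F)F)c4ccc(OC)c(-c5c(OC)ccc6ccc(=O)oc56)c4oc3=O)cc2o1 | intermediate
15 | 7-methoxy-8-(7-methoxy-2-oxo-2H-chromen-8-yl)-3-[(2-oxo-2H-chromen-7-yl)oxy]-2H-chromen-2-one (triumbelletin dimethyl ether) | O=c1ccc2ccc(Oc3cc4ccc(OC)c(-c5c(OC)ccc6ccc(=O)oc56)c4oc3=O)cc2o1 | intermediate
16 | triumbelletin | O=c1ccc2ccc(Oc3cc4ccc(O)c(-c5c(O)ccc6ccc(=O)oc56)c4oc3=O)cc2o1 | target

## Step count and least certain steps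

Total: 12 steps. Longest linear sequence: 9 steps (steps 4 to 12 from 5; equally steps 1 to 3 and 7 to 12 from 1).

**Step 9 (key step).** The carbenoid may attack C8 or C6 of the electron-rich carbocycle of 1 in a Friedel–Crafts sense and give C-arylation. It may undergo Wolff ring contraction when little donor is in solution, since 1 dissolves only moderately. It may also be taken up a second time by the enol O–H of 13. The fallback forms the ether from its other side. Starting from 12, the rhodium-catalysed insertion would be run with 4-methoxybenzyl alcohol, a small, soluble and purely oxygen-nucleophilic donor (Rh2(OAc)4, ClCH2CH2Cl, 80 °C). This should give 4-hydroxy-7-methoxy-3-[(4-methoxyphenyl)methoxy]-8-(7-methoxy-2-oxo-2H-chromen-8-yl)-2H-chromen-2-one F1. Triflation as in step 10 would give the 4-triflate F2, and formate reduction as in step 11 the 3-(4-methoxybenzyloxy)coumarin F3. CF3CO2H with anisole in CH2Cl2 would then free 3-hydroxy-7-methoxy-8-(7-methoxy-2-oxo-2H-chromen-8-yl)-2H-chromen-2-one F4. A Chan–Lam coupling of F4 with (2-oxo-2H-chromen-7-yl)boronic acid F5 (Cu(OAc)2, pyridine, 4 Å sieves, air, CH2Cl2) would form the O–C7 bond and rejoin the route at 15.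

**Step 7.** Transmetalation at a palladium aryl with two ortho oxygens is slow, so protodeboronation of 4 may outrun it, and oxidative addition to the electron-rich enolate form of 10 is not fast either. The fallback replaces boron by tin, which cannot be lost by protonolysis under neutral, anhydrous conditions. From 3, hexamethylditin and Pd(PPh3)4 in toluene at 110 °C would give 7-methoxy-8-(trimethylstannyl)-2H-chromen-2-one F6. A copper-assisted Stille coupling of F6 with 10 (Pd(PPh3)4, CuI, CsF in excess, DMF, 50 °C) would rejoin the route at 11.

**Step 11.** The electron-poor enol triflate may lose its sulfonyl group to formate or the amine by S–O cleavage, which returns 13, or may suffer addition–elimination at C4. Either can be faster than oxidative addition at a carbon flanked by the 3-aryloxy group and the peri C5–H. The fallback leaves out the sulfonate and the palladium hydride. From 13, POCl3 with BnEt3NCl in MeCN at 80 °C would give 4-chloro-7-methoxy-8-(7-methoxy-2-oxo-2H-chromen-8-yl)-3-[(2-oxo-2H-chromen-7-yl)oxy]-2H-chromen-2-one F7. Zinc dust in AcOH at 60 °C, the classical dechlorination of 4-chlorocoumarins, would reduce the C4–Cl bond and rejoin the route at 15.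

## Further compounds

F1 | step 9 | 4-hydroxy-7-methoxy-3-[(4-methoxyphenyl)methoxy]-8-(7-methoxy-2-oxo-2H-chromen-8-yl)-2H-chromen-2-one | COc1ccc(COc2c(O)c3ccc(OC)c(-c4c(OC)ccc5ccc(=O)oc45)c3oc2=O)cc1
F2 | step 9 | 7-methoxy-3-[(4-methoxyphenyl)methoxy]-8-(7-methoxy-2-oxo-2H-chromen-8-yl)-2-oxo-2H-chromen-4-yl trifluoromethanesulfonate | COc1ccc(COc2c(OS(=O)(=O)C(F)(F)F)c3ccc(OC)c(-c4c(OC)ccc5ccc(=O)oc45)c3oc2=O)cc1
F3 | step 9 | 7-methoxy-3-[(4-methoxyphenyl)methoxy]-8-(7-methoxy-2-oxo-2H-chromen-8-yl)-2H-chromen-2-one | COc1ccc(COc2cc3ccc(OC)c(-c4c(OC)ccc5ccc(=O)oc45)c3oc2=O)cc1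
F4 | step 9 | 3-hydroxy-7-methoxy-8-(7-methoxy-2-oxo-2H-chromen-8-yl)-2H-chromen-2-one | COc1ccc2cc(O)c(=O)oc2c1-c1c(OC)ccc2ccc(=O)oc12
F5 | step 9 | (2-oxo-2H-chromen-7-yl)boronic acid | OB(O)c1ccc2ccc(=O)oc2c1
F6 | step 7 | 7-methoxy-8-(trimethylstannyl)-2H-chromen-2-one | COc1ccc2ccc(=O)oc2c1[Sn](C)(C)C
F7 | step 11 | 4-chloro-7-methoxy-8-(7-methoxy-2-oxo-2H-chromen-8-yl)-3-[(2-oxo-2H-chromen-7-yl)oxy]-2H-chromen-2-one | O=c1ccc2ccc(Oc3c(Cl)c4ccc(OC)c(-c5c(OC)ccc6ccc(=O)oc56)c4oc3=O)cc2o1
A1 | alternative 1 | methyl 3-(2,6-dimethoxyphenyl)-2,4-dihydroxybenzoate | COC(=O)c1ccc(O)c(-c2c(OC)cccc2OC)c1O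
A2 | alternative 1 | 2-(2,6-dimethoxyphenyl)-1-methoxy-1,3-bis(trimethylsilyloxy)buta-1,3-diene | COC(O[Si](C)(C)C)=C(C(=C)O[Si](C)(C)C)c1c(OC)cccc1OC
A3 | alternative 1 | methyl propiolate | C#CC(=O)OC
A4 | alternative 2 | triumbelletin diacetate, 8-[7-(acetyloxy)-2-oxo-2H-chromen-8-yl]-2-oxo-3-[(2-oxo-2H-chromen-7-yl)oxy]-2H-chromen-7-yl acetate | O=c1ccc2ccc(Oc3cc4ccc(OC(C)=O)c(-c5c(OC(C)=O)ccc6ccc(=O)oc56)c4oc3=O)cc2o1
A5 | alternative 2 | 2-[(2-oxo-2H-chromen-7-yl)oxy]acetic acid | O=C(O)COc1ccc2ccc(=O)oc2c1
A6 | alternative 2 | 2,4-dihydroxy-3-(7-hydroxy-2-oxo-2H-chromen-8-yl)benzaldehyde | O=Cc1ccc(O)c(-c2c(O)ccc3ccc(=O)oc23)c1O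
A7 | alternative 3 | triumbelletin dimethyl ether (the same compound as 15) | O=c1ccc2ccc(Oc3cc4ccc(OC)c(-c5c(OC)ccc6ccc(=O)oc56)c4oc3=O)cc2o1
A8 | alternative 3 | 3-hydroxy-7-methoxy-8-(7-methoxy-2-oxo-2H-chromen-8-yl)-2H-chromen-2-one | COc1ccc2cc(O)c(=O)oc2c1-c1c(OC)ccc2ccc(=O)oc12
A9 | alternative 3 | (2-oxo-2H-chromen-7-yl)boronic acid | OB(O)c1ccc2ccc(=O)oc2c1
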